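## Retrosynthetic overview

- The target is a 6,12-elemanolide. The γ-lactone (O6 to C12) is closed last, the C8 ester comes from (R)-3-hydroxy-2-methylpropanoic acid, and the only carbocycle (C5–C6–C7–C8–C9–C10) is opened at C7–C8.
- Enabling feature: O8–C8 is homoallylic to the exocyclic C11=C13 methylene through C7, so O–C8–C7–C11=C13 is the retron of a carbonyl allylation. C7–C8 lies in the cyclohexane only, so the cut gives an acyclic C8 aldehyde carrying a (Z)-2-(methoxycarbonyl)allylboronate (C13–C11=C7); two natively electrophilic carbons (aldehyde C8, acrylate β-carbon C7) are joined after polarity reversal of C7.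
- The acyclic chain takes C6 from D-malic acid and sets C5/C10 in one chelate-controlled dianionic ester-enolate Claisen rearrangement. The C4 carboxyl becomes the C4(=C3H2)C15H2O unit; the C7 ester becomes an ynoate and then the allylboronate.
- Ring order: cyclohexane first (key step, sets C7 and C8), γ-lactone last.

Key step: step 13

Remark: locants C1–C15 are the elemanolide locants of the target (C10 quaternary, C5 bearing C4(=C3)C15, C6 lactone carbinol, C7 bearing C11(=C13)C12, C8 acyloxy carbon, C9 methylene); D-malic acid is the (R)-acid, and tributyl[(methoxymethoxy)methyl]stannane and 2-(iodomethyl)pinacolborane (ICH2Bpin) are taken as purchased reagents.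

## Route

Step 1
Reactants: 1 tert-butyl(but-3-yn-1-yloxy)dimethylsilane
Product: 3 (E)-5-(tert-butyldimethylsilyloxy)-3-methylpent-2-en-1-ol, via alkenylalane 2 (not isolated)
Conditions: Me3Al (2.5 equiv), Cp2ZrCl2 (0.25 equiv), CH2Cl2, 0 °C to rt; then n-BuLi, THF, −78 °C; (CH2O)n, −78 °C to rt; aq. potassium sodium tartrate
Reagents that add atoms: trimethylaluminium C[Al](C)C; formaldehyde (as paraformaldehyde) C=O
Why: Zirconium-catalysed syn-carboalumination of the terminal alkyne (Negishi carboalumination) puts methyl on the internal carbon cis to aluminium, and hydroxymethylation of the derived alanate with retention should give the pure (E)-allylic alcohol whose geometry later fixes C10.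

Step 2
Reactants: 4 D-malic acid
Product: 5 2-[(4R)-2,2-dimethyl-5-oxo-1,3-dioxolan-4-yl]acetic acid
Conditions: Me2C(OMe)2, PPTS (cat.), rt
Reagents that add atoms: 2,2-dimethoxypropane COC(C)(C)OC
Why: Acid-catalysed acetonide (1,3-dioxolan-4-one) formation ties up the α-hydroxy acid unit and leaves only the future C4 carboxyl free; the C6 stereocentre comes from the chiral pool and is not touched.

Step 3
Reactants: 5 2-[(4R)-2,2-dimethyl-5-oxo-1,3-dioxolan-4-yl]acetic acid; 3 (E)-5-(tert-butyldimethylsilyloxy)-3-methylpent-2-en-1-ol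
Product: 6 (E)-5-(tert-butyldimethylsilyloxy)-3-methylpent-2-en-1-yl 2-[(4R)-2,2-dimethyl-5-oxo-1,3-dioxolan-4-yl]acetate
Conditions: DCC, DMAP (cat.), CH2Cl2, 0 °C to rt
Reagents that add atoms: none
Why: Steglich esterification of the free carboxyl with the primary allylic alcohol should proceed without touching the dioxolanone or the alkene geometry.

Step 4
Reactants: 6 (E)-5-(tert-butyldimethylsilyloxy)-3-methylpent-2-en-1-yl 2-[(4R)-2,2-dimethyl-5-oxo-1,3-dioxolan-4-yl]acetate
Product: 7 1-methyl 4-[(E)-5-(tert-butyldimethylsilyloxy)-3-methylpent-2-en-1-yl] (2R)-2-hydroxybutanedioate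
Conditions: K2CO3 (0.1 equiv), MeOH, 0 °C, 30 min
Reagents that add atoms: methanol CO
Why: Base-catalysed methanolysis opens the activated dioxolanone (acyl acetal) much faster than the ordinary allylic ester exchanges, which should free the C6 hydroxyl and give the C7 methyl ester.

Step 5
Reactants: 7 1-methyl 4-[(E)-5-(tert-butyldimethylsilyloxy)-3-methylpent-2-en-1-yl] (2R)-2-hydroxybutanedioate
Product: 9 (2S,3S)-3-[2-(tert-butyldimethylsilyloxy)ethyl]-2-[(1R)-1-hydroxy-2-methoxy-2-oxoethyl]-3-methylpent-4-enoic acid, via dianion 8 (not isolated)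
Conditions: LiN(i-Pr)2 (2.3 equiv), THF, −78 °C, then −78 to 25 °C (40 °C if needed); 1 M HCl to pH 3, 0 °C
Reagents that add atoms: none
Why: Dianionic ester-enolate Claisen rearrangement ([3,3], Ireland–Claisen family): the lithium chelate between the C6 alkoxide and the enolate oxygen fixes the enolate geometry (C6 cis to OLi) and screens the face carrying CO2Me, and the (E)-allyl terminus reacts through a chair, so that C5 and the quaternary C10 should be set together, anti to the carbinol as in Fráter–Seebach alkylations of malates.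

Step 6
Reactants: 9 (2S,3S)-3-[2-(tert-butyldimethylsilyloxy)ethyl]-2-[(1R)-1-hydroxy-2-methoxy-2-oxoethyl]-3-methylpent-4-enoic acid
Product: 11 (2S,3S)-2-[(1R)-1-(tert-butyldimethylsilyloxy)-2-methoxy-2-oxoethyl]-3-[2-(tert-butyldimethylsilyloxy)ethyl]-3-methylpent-4-enoic acid, via silyl ester 10 (not isolated)
Conditions: TBSOTf (2.3 equiv), 2,6-lutidine, CH2Cl2, −78 to 0 °C; then K2CO3, MeOH/THF/H2O, 0 °C; pH 4
Reagents that add atoms: tert-butyldimethylsilyl trifluoromethanesulfonate CC(C)(C)[Si](C)(C)OS(=O)(=O)C(F)(F)F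
Why: Silylation of the hindered C6 hydroxyl followed by selective hydrolysis of the labile silyl ester should protect O6 (no β-lactone now, no butenolide later) without affecting any stereocentre.

Step 7
Reactants: 11 (2S,3S)-2-[(1R)-1-(tert-butyldimethylsilyloxy)-2-methoxy-2-oxoethyl]-3-[2-(tert-butyldimethylsilyloxy)ethyl]-3-methylpent-4-enoic acid
Product: 13 methyl (2R,3S,4S)-2-(tert-butyldimethylsilyloxy)-4-[2-(tert-butyldimethylsilyloxy)ethyl]-3-[2-(methoxymethoxy)acetyl]-4-methylhex-5-enoate, via acid chloride 12 (not isolated)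
Conditions: Me2C=C(Cl)NMe2, CH2Cl2, 0 °C to rt; then Bu3SnCH2OCH2OMe, PdCl2(PPh3)2 (5 mol %), toluene, 60 °C
Reagents that add atoms: tributyl[(methoxymethoxy)methyl]stannane CCCC[Sn](CCCC)(CCCC)COCOC
Why: Neutral acid chloride formation with the α-chloroenamine followed by Migita–Kosugi–Stille acylation with an α-alkoxymethylstannane should give the α-alkoxy ketone chemoselectively beside the C7 methyl ester and, being base-free, without epimerising the enolisable C5 centre.

Step 8
Reactants: 13 methyl (2R,3S,4S)-2-(tert-butyldimethylsilyloxy)-4-[2-(tert-butyldimethylsilyloxy)ethyl]-3-[2-(methoxymethoxy)acetyl]-4-methylhex-5-enoate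
Product: 14 methyl (2R,3R,4S)-2-(tert-butyldimethylsilyloxy)-4-[2-(tert-butyldimethylsilyloxy)ethyl]-3-[3-(methoxymethoxy)prop-1-en-2-yl]-4-methylhex-5-enoate
Conditions: Zn, CH2Br2, TiCl4, THF/CH2Cl2, 0 °C to rt
Reagents that add atoms: dibromomethane BrCBr
Why: Takai–Lombardo methylenation is non-basic, so the hindered enolisable ketone should be converted into the C4=C3 alkene without epimerisation at C5 or β-elimination of the C6 silyloxy group, and the ester is not attacked.

Step 9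
Reactants: 14 methyl (2R,3R,4S)-2-(tert-butyldimethylsilyloxy)-4-[2-(tert-butyldimethylsilyloxy)ethyl]-3-[3-(methoxymethoxy)prop-1-en-2-yl]-4-methylhex-5-enoate
Product: 16 (3R,4R,5S)-3-(tert-butyldimethylsilyloxy)-5-[2-(tert-butyldimethylsilyloxy)ethyl]-4-[3-(methoxymethoxy)prop-1-en-2-yl]-5-methylhept-6-en-1-yne, via aldehyde 15 (not isolated)
Conditions: i-Bu2AlH (1.1 equiv), CH2Cl2, −78 °C; then MeOH, K2CO3, MeC(O)C(N2)P(O)(OMe)2, −78 °C to rt
Reagents that add atoms: dimethyl (1-diazo-2-oxopropyl)phosphonate CC(=O)C(=[N+]=[N-])P(=O)(OC)OC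
Why: Half-reduction of the α-silyloxy ester (tetrahedral aluminium hemiacetal stable at −78 °C) and in situ Seyferth–Gilbert homologation with the Ohira–Bestmann reagent should give the terminal alkyne under carbonate conditions that normally preserve α-silyloxy stereocentres.

Step 10
Reactants: 16 (3R,4R,5S)-3-(tert-butyldimethylsilyloxy)-5-[2-(tert-butyldimethylsilyloxy)ethyl]-4-[3-(methoxymethoxy)prop-1-en-2-yl]-5-methylhept-6-en-1-yne
Product: 17 methyl (4R,5R,6S)-4-(tert-butyldimethylsilyloxy)-6-[2-(tert-butyldimethylsilyloxy)ethyl]-5-[3-(methoxymethoxy)prop-1-en-2-yl]-6-methyloct-7-en-2-ynoate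
Conditions: n-BuLi, THF, −78 °C; ClCO2Me, −78 to 0 °C
Reagents that add atoms: methyl chloroformate COC(=O)Cl
Why: Acylation of the lithium acetylide with a chloroformate should give the ynoate that carries C11 and C12.

Step 11
Reactants: 17 methyl (4R,5R,6S)-4-(tert-butyldimethylsilyloxy)-6-[2-(tert-butyldimethylsilyloxy)ethyl]-5-[3-(methoxymethoxy)prop-1-en-2-yl]-6-methyloct-7-en-2-ynoate
Product: 19 methyl (2Z,4S,5R,6S)-4-(tert-butyldimethylsilyloxy)-6-[2-(tert-butyldimethylsilyloxy)ethyl]-5-[3-(methoxymethoxy)prop-1-en-2-yl]-6-methyl-2-[(4,4,5,5-tetramethyl-1,3,2-dioxaborolan-2-yl)methyl]octa-2,7-dienoate, via alkenylalane 18 (not isolated)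
Conditions: i-Bu2AlH (1.3 equiv), HMPA (3 equiv), THF, 0 °C; then ICH2Bpin, 0 °C to rt
Reagents that add atoms: 2-(iodomethyl)-4,4,5,5-tetramethyl-1,3,2-dioxaborolane ICB1OC(C)(C)C(C)(C)O1
Why: Conjugate hydroalumination of the ynoate by the i-Bu2AlH–HMPA complex delivers H to C7 and aluminium to C11 on the same side, and alkylation of the α-aluminated acrylate with the iodomethylboronate with retention (the established entry to 2-(alkoxycarbonyl)allylboronates) should give the (Z)-enoate with C6 cis to the ester and trans to CH2B, which turns the electrophilic β-carbon C7 into the nucleophilic γ-carbon of an allylboronate.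

Step 12
Reactants: 19 methyl (2Z,4S,5R,6S)-4-(tert-butyldimethylsilyloxy)-6-[2-(tert-butyldimethylsilyloxy)ethyl]-5-[3-(methoxymethoxy)prop-1-en-2-yl]-6-methyl-2-[(4,4,5,5-tetramethyl-1,3,2-dioxaborolan-2-yl)methyl]octa-2,7-dienoate
Product: 20 methyl (2Z,4S,5R,6S)-4-(tert-butyldimethylsilyloxy)-6-(2-hydroxyethyl)-5-[3-(methoxymethoxy)prop-1-en-2-yl]-6-methyl-2-[(4,4,5,5-tetramethyl-1,3,2-dioxaborolan-2-yl)methyl]octa-2,7-dienoate
Conditions: CSA (0.1 equiv), MeOH/CH2Cl2 (1:1), 0 °C
Reagents that add atoms: none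
Why: Acid-catalysed methanolysis should remove the primary silyl ether much faster than the hindered secondary one at C6, and the pinacol boronate and the MOM ether are stable to these conditions.

Step 13
Reactants: 20 methyl (2Z,4S,5R,6S)-4-(tert-butyldimethylsilyloxy)-6-(2-hydroxyethyl)-5-[3-(methoxymethoxy)prop-1-en-2-yl]-6-methyl-2-[(4,4,5,5-tetramethyl-1,3,2-dioxaborolan-2-yl)methyl]octa-2,7-dienoate
Product: 23 methyl 2-[(1R,2R,3R,4S,6S)-2-(tert-butyldimethylsilyloxy)-4-ethenyl-6-hydroxy-3-[3-(methoxymethoxy)prop-1-en-2-yl]-4-methylcyclohexyl]prop-2-enoate, via aldehyde 21 (not isolated), via pinacol borate 22 (not isolated)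
Conditions: Dess–Martin periodinane (1.3 equiv), NaHCO3, CH2Cl2, 0 °C to rt; filtration; toluene (0.01 M), 60 °C; aq. NaHCO3
Reagents that add atoms: none
Why: Dess–Martin oxidation unveils the C8 aldehyde, whose oxygen binds the boron of the tethered (Z)-2-(methoxycarbonyl)allyl pinacolboronate so that the γ-carbon C7 adds to C8 through a closed six-membered chair transition state (B, O, C8, C7, C11, C13) with allyl transposition to the C11=C13 methylene, the borate being hydrolysed on work-up. The closest known reaction types are the intramolecular allylboration of ω-formyl γ-substituted allylboronates to trans-2-alkenylcyclohexanols and the allylboration of aldehydes with 3-substituted 2-(alkoxycarbonyl)allylboronates that gives anti γ-hydroxy α-methylene esters. The cyclohexane C5–C6–C7–C8–C9–C10 is closed by a 6-exo-trig addition to the carbonyl carbon with the allyl π bond exocyclic to the new ring (type 1 intramolecular allylboration) through a trans-decalin-like bicyclic transition state. C7 and C8 are set relative to each other by the boronate geometry (C6 trans to CH2B and hence equatorial in the boron chair, C9 of the aldehyde also equatorial), which should give the 7,8-anti product with H7 and H8 trans-diaxial; relative to C5, C6 and C10 they are set by the carbocyclic chair that keeps the C5 alkenyl group, the C6 silyloxy group and the C10 vinyl group equatorial and only the C10 methyl axial, the other chair placing all three axial with a syn-diaxial silyloxy/vinyl contact and the 8-epimer requiring the carbonyl oxygen syn-diaxial to the C10 methyl. The step needs chemoselectivity for allylboration over a carbonyl-ene reaction of the aldehyde with the C3=C4 alkene, over Cope rearrangement of the C3=C4–C5–C10–C1=C2 1,5-diene and over lactonisation of the new C8 borate onto C12; this is secured by the absence of any Lewis acid, a temperature of 60 °C or below, the silyl group on O6 (no butenolide, no second hydroxyl) and a neutral hydrolytic work-up.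

Step 14
Reactants: 24 methyl (R)-3-hydroxy-2-methylpropanoate
Product: 25 methyl (R)-3-(tert-butyldimethylsilyloxy)-2-methylpropanoate
Conditions: TBSCl, imidazole, CH2Cl2, rt
Reagents that add atoms: tert-butyldimethylsilyl chloride CC(C)(C)[Si](C)(C)Cl
Why: Standard silylation of the primary alcohol; the C2′ stereocentre is taken from the chiral pool and is not involved.

Step 15
Reactants: 25 methyl (R)-3-(tert-butyldimethylsilyloxy)-2-methylpropanoate
Product: 26 (R)-3-(tert-butyldimethylsilyloxy)-2-methylpropanoic acid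
Conditions: LiOH, THF/H2O, 0 °C to rt; 1 M HCl to pH 3
Reagents that add atoms: lithium hydroxide [Li+].[OH-]
Why: Mild saponification (acyl–oxygen cleavage) at low temperature should give the acid without epimerisation or β-elimination at the α-stereocentre.

Step 16
Reactants: 23 methyl 2-[(1R,2R,3R,4S,6S)-2-(tert-butyldimethylsilyloxy)-4-ethenyl-6-hydroxy-3-[3-(methoxymethoxy)prop-1-en-2-yl]-4-methylcyclohexyl]prop-2-enoate; 26 (R)-3-(tert-butyldimethylsilyloxy)-2-methylpropanoic acid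
Product: 27 (1S,2R,3R,4R,5S)-3-(tert-butyldimethylsilyloxy)-5-ethenyl-2-(3-methoxy-3-oxoprop-1-en-2-yl)-4-[3-(methoxymethoxy)prop-1-en-2-yl]-5-methylcyclohexyl (2R)-3-(tert-butyldimethylsilyloxy)-2-methylpropanoate
Conditions: EDC·HCl, DMAP, CH2Cl2, 0 °C to rt
Reagents that add atoms: none
Why: Carbodiimide/DMAP (Steglich) acylation of the only free hydroxyl, the equatorial C8–OH, should proceed with retention at C8 and without epimerisation of the acid at C2′ under these mild conditions.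

Step 17
Reactants: 27 (1S,2R,3R,4R,5S)-3-(tert-butyldimethylsilyloxy)-5-ethenyl-2-(3-methoxy-3-oxoprop-1-en-2-yl)-4-[3-(methoxymethoxy)prop-1-en-2-yl]-5-methylcyclohexyl (2R)-3-(tert-butyldimethylsilyloxy)-2-methylpropanoate
Product: 28 (1S,2R,3R,4R,5S)-3-(tert-butyldimethylsilyloxy)-5-ethenyl-4-(3-hydroxyprop-1-en-2-yl)-2-(3-methoxy-3-oxoprop-1-en-2-yl)-5-methylcyclohexyl (2R)-3-(tert-butyldimethylsilyloxy)-2-methylpropanoate
Conditions: Me2BBr, CH2Cl2, −78 °C; then sat. aq. NaHCO3/THF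
Reagents that add atoms: none
Why: Bromodimethylborane cleaves the MOM acetal at −78 °C through the bromomethyl ether, which hydrolyses on quench; silyl ethers, esters and alkenes are expected to survive.

Step 18
Reactants: 28 (1S,2R,3R,4R,5S)-3-(tert-butyldimethylsilyloxy)-5-ethenyl-4-(3-hydroxyprop-1-en-2-yl)-2-(3-methoxy-3-oxoprop-1-en-2-yl)-5-methylcyclohexyl (2R)-3-(tert-butyldimethylsilyloxy)-2-methylpropanoate
Product: 30 (3aR,4S,6S,7R,7aR)-6-ethenyl-7-(3-hydroxyprop-1-en-2-yl)-6-methyl-3-methylidene-2-oxooctahydro-1-benzofuran-4-yl (2R)-3-hydroxy-2-methylpropanoate, via hydroxy ester 29 (not isolated)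
Conditions: HF·pyridine, THF, 0 °C to rt; then TsOH·H2O (0.1 equiv), CH2Cl2, rt
Reagents that add atoms: none
Why: Desilylation frees O6 and the side-chain hydroxyl, and acid-catalysed 5-exo-trig transesterification of the equatorial C6 hydroxyl onto the neighbouring equatorial acrylate (O8 is acylated, so only the 6,12-lactone can form) should close the trans-fused α-methylene-γ-butyrolactone without touching any stereocentre.

## Compound list

1 | tert-butyl(but-3-yn-1-yloxy)dimethylsilane | C#CCCO[Si](C)(C)C(C)(C)C | starting material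
2 | (E)-[4-(tert-butyldimethylsilyloxy)-2-methylbut-1-en-1-yl]dimethylalane | C[Al](C)/C=C(\C)CCO[Si](C)(C)C(C)(C)C | intermediate
3 | (E)-5-(tert-butyldimethylsilyloxy)-3-methylpent-2-en-1-ol | OC/C=C(\C)CCO[Si](C)(C)C(C)(C)C | intermediate
4 | D-malic acid, (R)-2-hydroxybutanedioic acid | OC(=O)C[C@@H](O)C(=O)O | starting material
5 | 2-[(4R)-2,2-dimethyl-5-oxo-1,3-dioxolan-4-yl]acetic acid | OC(=O)C[C@H]1OC(C)(C)OC1=O | intermediate
6 | (E)-5-(tert-butyldimethylsilyloxy)-3-methylpent-2-en-1-yl 2-[(4R)-2,2-dimethyl-5-oxo-1,3-dioxolan-4-yl]acetate | CC(C)(C)[Si](C)(C)OCC/C(C)=C/COC(=O)C[C@H]1OC(C)(C)OC1=O | intermediate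
7 | 1-methyl 4-[(E)-5-(tert-butyldimethylsilyloxy)-3-methylpent-2-en-1-yl] (2R)-2-hydroxybutanedioate | COC(=O)[C@H](O)CC(=O)OC/C=C(\C)CCO[Si](C)(C)C(C)(C)C | intermediate
8 | dilithium alkoxide enolate of 7 (C5=C4 enolate; C6 cis to OLi) | [Li+].[Li+].COC(=O)[C@H]([O-])/C=C(\[O-])OC/C=C(\C)CCO[Si](C)(C)C(C)(C)C | intermediate
9 | (2S,3S)-3-[2-(tert-butyldimethylsilyloxy)ethyl]-2-[(1R)-1-hydroxy-2-methoxy-2-oxoethyl]-3-methylpent-4-enoic acid (5S,6R,10S in elemanolide locants) | C=C[C@]([C@@H]([C@@H](O)C(=O)OC)C(=O)O)(C)CCO[Si](C)(C)C(C)(C)C | intermediate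
10 | tert-butyldimethylsilyl ester of acid 11 | C=C[C@]([C@@H]([C@@H](O[Si](C)(C)C(C)(C)C)C(=O)OC)C(=O)O[Si](C)(C)C(C)(C)C)(C)CCO[Si](C)(C)C(C)(C)C | intermediate
11 | (2S,3S)-2-[(1R)-1-(tert-butyldimethylsilyloxy)-2-methoxy-2-oxoethyl]-3-[2-(tert-butyldimethylsilyloxy)ethyl]-3-methylpent-4-enoic acid | C=C[C@]([C@@H]([C@@H](O[Si](C)(C)C(C)(C)C)C(=O)OC)C(=O)O)(C)CCO[Si](C)(C)C(C)(C)C | intermediate
12 | acid chloride of 11 (5S,6R,10S) | C=C[C@]([C@@H]([C@@H](O[Si](C)(C)C(C)(C)C)C(=O)OC)C(=O)Cl)(C)CCO[Si](C)(C)C(C)(C)C | intermediate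
13 | methyl (2R,3S,4S)-2-(tert-butyldimethylsilyloxy)-4-[2-(tert-butyldimethylsilyloxy)ethyl]-3-[2-(methoxymethoxy)acetyl]-4-methylhex-5-enoate | C=C[C@]([C@@H]([C@@H](O[Si](C)(C)C(C)(C)C)C(=O)OC)C(=O)COCOC)(C)CCO[Si](C)(C)C(C)(C)C | intermediate
14 | methyl (2R,3R,4S)-2-(tert-butyldimethylsilyloxy)-4-[2-(tert-butyldimethylsilyloxy)ethyl]-3-[3-(methoxymethoxy)prop-1-en-2-yl]-4-methylhex-5-enoate | C=C[C@]([C@@H]([C@@H](O[Si](C)(C)C(C)(C)C)C(=O)OC)C(=C)COCOC)(C)CCO[Si](C)(C)C(C)(C)C | intermediate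
15 | (2R,3R,4S)-2-(tert-butyldimethylsilyloxy)-4-[2-(tert-butyldimethylsilyloxy)ethyl]-3-[3-(methoxymethoxy)prop-1-en-2-yl]-4-methylhex-5-enal | C=C[C@]([C@@H]([C@@H](O[Si](C)(C)C(C)(C)C)C=O)C(=C)COCOC)(C)CCO[Si](C)(C)C(C)(C)C | intermediate
16 | (3R,4R,5S)-3-(tert-butyldimethylsilyloxy)-5-[2-(tert-butyldimethylsilyloxy)ethyl]-4-[3-(methoxymethoxy)prop-1-en-2-yl]-5-methylhept-6-en-1-yne | C=C[C@]([C@@H]([C@@H](O[Si](C)(C)C(C)(C)C)C#C)C(=C)COCOC)(C)CCO[Si](C)(C)C(C)(C)C | intermediate
17 | methyl (4R,5R,6S)-4-(tert-butyldimethylsilyloxy)-6-[2-(tert-butyldimethylsilyloxy)ethyl]-5-[3-(methoxymethoxy)prop-1-en-2-yl]-6-methyloct-7-en-2-ynoate | C=C[C@]([C@@H]([C@@H](O[Si](C)(C)C(C)(C)C)C#CC(=O)OC)C(=C)COCOC)(C)CCO[Si](C)(C)C(C)(C)C | intermediate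
18 | methyl (2E,4R,5R,6S)-2-(diisobutylalumanyl)-4-(tert-butyldimethylsilyloxy)-6-[2-(tert-butyldimethylsilyloxy)ethyl]-5-[3-(methoxymethoxy)prop-1-en-2-yl]-6-methylocta-2,7-dienoate | C=C[C@]([C@@H]([C@@H](O[Si](C)(C)C(C)(C)C)/C=C(/[Al](CC(C)C)CC(C)C)C(=O)OC)C(=C)COCOC)(C)CCO[Si](C)(C)C(C)(C)C | intermediate
19 | methyl (2Z,4S,5R,6S)-4-(tert-butyldimethylsilyloxy)-6-[2-(tert-butyldimethylsilyloxy)ethyl]-5-[3-(methoxymethoxy)prop-1-en-2-yl]-6-methyl-2-[(4,4,5,5-tetramethyl-1,3,2-dioxaborolan-2-yl)methyl]octa-2,7-dienoate | C=C[C@]([C@@H]([C@@H](O[Si](C)(C)C(C)(C)C)/C=C(/CB1OC(C)(C)C(C)(C)O1)C(=O)OC)C(=C)COCOC)(C)CCO[Si](C)(C)C(C)(C)C | intermediate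
20 | methyl (2Z,4S,5R,6S)-4-(tert-butyldimethylsilyloxy)-6-(2-hydroxyethyl)-5-[3-(methoxymethoxy)prop-1-en-2-yl]-6-methyl-2-[(4,4,5,5-tetramethyl-1,3,2-dioxaborolan-2-yl)methyl]octa-2,7-dienoate | C=C[C@]([C@@H]([C@@H](O[Si](C)(C)C(C)(C)C)/C=C(/CB1OC(C)(C)C(C)(C)O1)C(=O)OC)C(=C)COCOC)(C)CCO | intermediate
21 | methyl (2Z,4S,5R,6S)-4-(tert-butyldimethylsilyloxy)-5-[3-(methoxymethoxy)prop-1-en-2-yl]-6-methyl-6-(2-oxoethyl)-2-[(4,4,5,5-tetramethyl-1,3,2-dioxaborolan-2-yl)methyl]octa-2,7-dienoate | C=C[C@]([C@@H]([C@@H](O[Si](C)(C)C(C)(C)C)/C=C(/CB1OC(C)(C)C(C)(C)O1)C(=O)OC)C(=C)COCOC)(C)CC=O | intermediate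
22 | O8-pinacolboryl derivative of 23 (5R,6R,7R,8S,10S) | C=C[C@]1(C)C[C@H](OB2OC(C)(C)C(C)(C)O2)[C@@H](C(=C)C(=O)OC)[C@H](O[Si](C)(C)C(C)(C)C)[C@H]1C(=C)COCOC | intermediate
23 | methyl 2-[(1R,2R,3R,4S,6S)-2-(tert-butyldimethylsilyloxy)-4-ethenyl-6-hydroxy-3-[3-(methoxymethoxy)prop-1-en-2-yl]-4-methylcyclohexyl]prop-2-enoate | C=C[C@]1(C)C[C@H](O)[C@@H](C(=C)C(=O)OC)[C@H](O[Si](C)(C)C(C)(C)C)[C@H]1C(=C)COCOC | intermediate
24 | methyl (R)-3-hydroxy-2-methylpropanoate | COC(=O)[C@H](C)CO | starting material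
25 | methyl (R)-3-(tert-butyldimethylsilyloxy)-2-methylpropanoate | COC(=O)[C@H](C)CO[Si](C)(C)C(C)(C)C | intermediate
26 | (R)-3-(tert-butyldimethylsilyloxy)-2-methylpropanoic acid | OC(=O)[C@H](C)CO[Si](C)(C)C(C)(C)C | intermediate
27 | (1S,2R,3R,4R,5S)-3-(tert-butyldimethylsilyloxy)-5-ethenyl-2-(3-methoxy-3-oxoprop-1-en-2-yl)-4-[3-(methoxymethoxy)prop-1-en-2-yl]-5-methylcyclohexyl (2R)-3-(tert-butyldimethylsilyloxy)-2-methylpropanoate | C=C[C@]1(C)C[C@H](OC(=O)[C@H](C)CO[Si](C)(C)C(C)(C)C)[C@@H](C(=C)C(=O)OC)[C@H](O[Si](C)(C)C(C)(C)C)[C@H]1C(=C)COCOC | intermediate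
28 | (1S,2R,3R,4R,5S)-3-(tert-butyldimethylsilyloxy)-5-ethenyl-4-(3-hydroxyprop-1-en-2-yl)-2-(3-methoxy-3-oxoprop-1-en-2-yl)-5-methylcyclohexyl (2R)-3-(tert-butyldimethylsilyloxy)-2-methylpropanoate | C=C[C@]1(C)C[C@H](OC(=O)[C@H](C)CO[Si](C)(C)C(C)(C)C)[C@@H](C(=C)C(=O)OC)[C@H](O[Si](C)(C)C(C)(C)C)[C@H]1C(=C)CO | intermediate
29 | (1S,2S,3R,4R,5S)-5-ethenyl-3-hydroxy-4-(3-hydroxyprop-1-en-2-yl)-2-(3-methoxy-3-oxoprop-1-en-2-yl)-5-methylcyclohexyl (2R)-3-hydroxy-2-methylpropanoate | C=C[C@]1(C)C[C@H](OC(=O)[C@H](C)CO)[C@@H](C(=C)C(=O)OC)[C@H](O)[C@H]1C(=C)CO | intermediate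
30 | (3aR,4S,6S,7R,7aR)-6-ethenyl-7-(3-hydroxyprop-1-en-2-yl)-6-methyl-3-methylidene-2-oxooctahydro-1-benzofuran-4-yl (2R)-3-hydroxy-2-methylpropanoate | C=C[C@]1(C)C[C@H](OC(=O)[C@H](C)CO)[C@H]2C(=C)C(=O)O[C@@H]2[C@H]1C(=C)CO | target

## Step count and risks

Total step count: 18. Longest linear sequence: 15 steps (steps 2–13 and 16–18 from D-malic acid; the branch through step 1 is equally long).

Steps most likely to fail:

1. Step 5 (dianionic Claisen rearrangement). The dianion may fragment (retro-aldol, ketene loss or β-elimination) before the [3,3] shift occurs at the temperature needed to build the quaternary carbon, and facial control may erode if the lithium chelate opens. Fallback: from hydroxy diester 7, silylation (TBSOTf, 2,6-lutidine) would give 1-methyl 4-allyl (2R)-2-(tert-butyldimethylsilyloxy)butanedioate F1. Enolisation with LiN(i-Pr)2 in THF/DMPU and trapping with Me3SiCl at −78 °C would give the ketene trimethylsilyl acetal F2 (C6 cis to OSiMe3). This should undergo Ireland–Claisen rearrangement at 25–50 °C through a chair, with the allyl unit anti to the silyloxy group in the A(1,3)-minimised conformer, to the trimethylsilyl ester F3. Aqueous work-up would return acid 11, so the route is rejoined after step 6.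

2. Step 11 (hydroalumination and borylmethylation). 1,2-Reduction of the ester, loss of alkene geometry through an aluminium allenolate, or slow alkylation of the hindered alkenylalane may intervene. Fallback: from ynoate 17, syn-hydrostannation (Bu3SnH, Pd(PPh3)4, THF, 0 °C) would place tin on C11 and give the α-stannyl enoate F4. Iododestannylation (I2, CH2Cl2, 0 °C) would give the α-iodo enoate F5 with retention. Negishi coupling of F5 with (pinacolboryl)methylzinc iodide (Pd(PPh3)4, THF, rt) would give allylboronate 19.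

3. Step 13 (key step). Addition of the electron-poor allylboronate may be slow enough for protodeboronation, aldehyde decomposition or the carbonyl-ene pathway to compete, or the facial preference may be lower than expected. Fallback: from ynoate 17, the same hydroalumination (alkenylalane 18) but with paraformaldehyde as electrophile would give the (Z)-2-(hydroxymethyl) enoate F6. Appel bromination (CBr4, PPh3, 0 °C) would give the allylic bromide F7. CSA/MeOH would free the primary alcohol F8, and Dess–Martin oxidation would give the bromo aldehyde F9. Nozaki–Hiyama–Kishi cyclisation (CrCl2, THF, rt, high dilution) generates an allylchromium reagent by reduction of the bromide; it should add through a chair transition state with the same all-equatorial preference and give hydroxy ester 23.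

## Further compounds

F1 | step 5 | 1-methyl 4-[(E)-5-(tert-butyldimethylsilyloxy)-3-methylpent-2-en-1-yl] (2R)-2-(tert-butyldimethylsilyloxy)butanedioate | COC(=O)[C@H](O[Si](C)(C)C(C)(C)C)CC(=O)OC/C=C(\C)CCO[Si](C)(C)C(C)(C)C
F2 | step 5 | ketene trimethylsilyl acetal of F1 (C6 cis to OSiMe3) | COC(=O)[C@H](O[Si](C)(C)C(C)(C)C)/C=C(\O[Si](C)(C)C)OC/C=C(\C)CCO[Si](C)(C)C(C)(C)C
F3 | step 5 | trimethylsilyl ester of acid 11 | C=C[C@]([C@@H]([C@@H](O[Si](C)(C)C(C)(C)C)C(=O)OC)C(=O)O[Si](C)(C)C)(C)CCO[Si](C)(C)C(C)(C)C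
F4 | step 11 | methyl (2E,4R,5R,6S)-4-(tert-butyldimethylsilyloxy)-6-[2-(tert-butyldimethylsilyloxy)ethyl]-5-[3-(methoxymethoxy)prop-1-en-2-yl]-6-methyl-2-(tributylstannyl)octa-2,7-dienoate | C=C[C@]([C@@H]([C@@H](O[Si](C)(C)C(C)(C)C)/C=C(/[Sn](CCCC)(CCCC)CCCC)C(=O)OC)C(=C)COCOC)(C)CCO[Si](C)(C)C(C)(C)C
F5 | step 11 | methyl (2E,4R,5R,6S)-4-(tert-butyldimethylsilyloxy)-6-[2-(tert-butyldimethylsilyloxy)ethyl]-2-iodo-5-[3-(methoxymethoxy)prop-1-en-2-yl]-6-methylocta-2,7-dienoate | C=C[C@]([C@@H]([C@@H](O[Si](C)(C)C(C)(C)C)/C=C(/I)C(=O)OC)C(=C)COCOC)(C)CCO[Si](C)(C)C(C)(C)C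
F6 | step 13 | methyl (2Z,4S,5R,6S)-4-(tert-butyldimethylsilyloxy)-6-[2-(tert-butyldimethylsilyloxy)ethyl]-2-(hydroxymethyl)-5-[3-(methoxymethoxy)prop-1-en-2-yl]-6-methylocta-2,7-dienoate | C=C[C@]([C@@H]([C@@H](O[Si](C)(C)C(C)(C)C)/C=C(/CO)C(=O)OC)C(=C)COCOC)(C)CCO[Si](C)(C)C(C)(C)C
F7 | step 13 | methyl (2E,4S,5R,6S)-2-(bromomethyl)-4-(tert-butyldimethylsilyloxy)-6-[2-(tert-butyldimethylsilyloxy)ethyl]-5-[3-(methoxymethoxy)prop-1-en-2-yl]-6-methylocta-2,7-dienoate | C=C[C@]([C@@H]([C@@H](O[Si](C)(C)C(C)(C)C)/C=C(/CBr)C(=O)OC)C(=C)COCOC)(C)CCO[Si](C)(C)C(C)(C)C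
F8 | step 13 | methyl (2E,4S,5R,6S)-2-(bromomethyl)-4-(tert-butyldimethylsilyloxy)-6-(2-hydroxyethyl)-5-[3-(methoxymethoxy)prop-1-en-2-yl]-6-methylocta-2,7-dienoate | C=C[C@]([C@@H]([C@@H](O[Si](C)(C)C(C)(C)C)/C=C(/CBr)C(=O)OC)C(=C)COCOC)(C)CCO
F9 | step 13 | methyl (2E,4S,5R,6S)-2-(bromomethyl)-4-(tert-butyldimethylsilyloxy)-5-[3-(methoxymethoxy)prop-1-en-2-yl]-6-methyl-6-(2-oxoethyl)octa-2,7-dienoate | C=C[C@]([C@@H]([C@@H](O[Si](C)(C)C(C)(C)C)/C=C(/CBr)C(=O)OC)C(=C)COCOC)(C)CC=O
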